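The easiest thing to do with this flask is to add up its columns.

- zeta: starting material 2 M; partner 2.1 M; free catalyst 200 mM; the very flask that is asked about, followed so far
- flask: starting material 2.0 M; partner 2.10 M; free catalyst 200 mM; time 2.5 h

zeta run (percent of the starting material charged)

| time / min | product / % | starting material / % |
|---|---|---|
| 20.0 | 54.3 | 41.4 |
| 50.0 | 70.2 | 24.1 |
| 90.0 | 78.6 | 16.6 |
| 150 | 83.6 | 10.6 |

(scatter of a reading: 0.3 percentage points)

- north-east: at 2.5 h add free catalyst, 100% of the amount charged, then wait 2.5 h
- north: at 2.5 h take out 90% of the product then present, then wait 2.5 h
- south: change nothing and wait 2.5 h more

- what is taken out of product is counted as made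
- the analysis behind the earlier runs scatters by 0.3 percentage points, standard deviation
- additions bring no volume worth counting

- product, in percent of the starting material first charged, at 2.5 h
- what to do for the largest gain in product; "none" if nothing gains more than 2 percentage points (north-east / north / south / none)
- product present, with what was taken out counted in, in percent of the starting material first charged, after north
- product present, with what was taken out counted in, in percent of the starting material first charged, after south

The last reading of the zeta run is this flask at the moment we act: product 83.6% at 150 min, which answers "now". With starting material 10.6%, a gap of 5.80% of the charge remains, uncertain by about 0.42 percentage points. We read that gap as starting material held one for one on dead catalyst. Product made per catalyst lost, the turnover number, is then product over gap, 14.4.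

If what still reacts splits the same way, product tops out at a ceiling of 93.5%. The catalyst charge can pay for a budget of 144% of the starting material. Turned round, a stall with starting material unused asks for a budget that falls short of the ceiling, but in this flask the budget is larger than the ceiling, by a factor of 1.54. So we expect this flask to slow rather than stop, with 58.0% of the catalyst read as lost.

The last two readings give a second-order constant of 0.0205 M⁻¹ min⁻¹. Held for 2.5 h, it leaves 4.99% starting material after south, hence product 88.8%. We take north as equal, having no reading that product slows the flask. North-east multiplies working catalyst by 3.38, which leaves 1.58% and product 92.0%, more than south.

The forecast gives 83.7%, 88% after south and 89% after north, and picks north-east, holding that “Fresh catalyst should at least double the rate”.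

The flask gives 83.6%, with 88.4% after south and 88.4% after north, while north-east gains 8.1 points, more than either other option.

    starting material + free catalyst ⇌ catalyst intermediate A (K = 0.0610 M⁻¹, k = 0.790 M⁻¹ s⁻¹)
    catalyst intermediate B → spent catalyst (k = 0.0150 s⁻¹)
    partner + catalyst intermediate A → catalyst intermediate B (k = 0.0660 M⁻¹ s⁻¹)
    catalyst intermediate B → free catalyst + product (k = 0.210 s⁻¹)

Left ten times as long, the flask holds 93.0% product at 1500 min, beside our ceiling of 93.5%. A neighbouring flask has 0.050 M of free catalyst, and the same turnover number gives it a budget of 36.0%, below the ceiling, so a stall is expected there. That flask gives 34.6% product, with 62.9% of its starting material unreacted, and at 150 min its catalyst stands at 98.8% spent and 1.08% free.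

The earlier runs and the new flask were computed from invented constants, and the scatter is random.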